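## Retrosynthetic overview

1. The target is 3,7,3',4'-tetrahydroxy-6-methyl-2'-prenylflavone. The plan rests on ring C, the pyran-4-one whose carbonyl carbon C4 lies between C4a of ring A and the C3–C2 unit that carries ring B, with O1 linking C8a to C2.
2. Last operations: the 3-OH is put on C3 of the finished flavone by lithiation–borylation–oxidation (step 9), which spares the prenyl alkene, and the three MOM ethers are then cleaved (step 10).
3. Ring C, the only ring made, is closed in step 8 from ortho-iodophenol 6 (ring A and O1), carbon monoxide 16 (C4) and arylacetylene 15 (C3, C2, ring B), forming C4a–C4, C4–C3 and O1–C2.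
4. Iodophenol 6 comes from 5-bromo-2-methylphenol (MOM ether, Br to OH, ortho-iodination), so the two ring-A oxygens never compete for the protecting group. Alkyne 15 comes from 4-bromocatechol (bis-MOM ether, metalation–prenylation between Br and OMOM, Sonogashira coupling, desilylation).
5. Ring order: rings A and B are bought as benzenes; ring C is formed last, in step 8.

Key step: step 8

Assumption: the target has no stereocentre and its only alkene carries two identical methyl groups, so the single-isomer requirement is met by the constitution alone and no stereocontrol is needed.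

## Route

Step 1
Reactants: 1 5-bromo-2-methylphenol
Product: 2 4-bromo-2-(methoxymethoxy)-1-methylbenzene
Conditions: MOMCl, i-Pr2NEt, CH2Cl2, 0 °C → rt
Reagents that add atoms: chloromethyl methyl ether, COCCl
Why: Williamson-type O-alkylation of the phenol with the reactive α-chloro ether should give the MOM acetal, and the aryl bromide is inert to the amine base.

Step 2
Reactants: 2 4-bromo-2-(methoxymethoxy)-1-methylbenzene
Product: 5 3-(methoxymethoxy)-4-methylphenol, via aryllithium 3 (not isolated), via dimethyl arylboronate 4 (not isolated)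
Conditions: n-BuLi, THF, −78 °C; B(OMe)3, −78 °C → rt; AcOH, 30 % aq H2O2, 0 °C
Reagents that add atoms: hydrogen peroxide, OO; trimethyl borate, COB(OC)OC (boron and methoxy groups of intermediate 4 only); n-butyllithium, [Li]CCCC (lithium of intermediate 3 only)
Why: Bromine–lithium exchange at −78 °C is faster than ortho or benzylic deprotonation, the aryllithium is trapped as the borate, and ipso oxidation of the C–B bond by hydrogen peroxide (boronate oxidation with 1,2-aryl shift) should deliver the phenol, the MOM acetal tolerating cold acetic acid for the short oxidation.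

Step 3
Reactants: 5 3-(methoxymethoxy)-4-methylphenol
Product: 6 2-iodo-5-(methoxymethoxy)-4-methylphenol
Conditions: I2, NaHCO3, THF/H2O, 0 °C → rt
Reagents that add atoms: iodine, II
Why: Electrophilic aromatic iodination under bicarbonate goes ortho to the free OH because the para position carries the methyl group, and of the two ortho sites the one para to the MOM ether is favoured over the crowded carbon between the two oxygens; the buffered medium keeps the acetal.

Step 4
Reactants: 7 4-bromocatechol
Product: 8 4-bromo-1,2-bis(methoxymethoxy)benzene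
Conditions: MOMCl, i-Pr2NEt, CH2Cl2, 0 °C → rt
Reagents that add atoms: chloromethyl methyl ether, COCCl
Why: Double Williamson-type O-alkylation of the catechol with MOMCl, the amine base avoiding the air-sensitive catecholate dianion.

Step 5
Reactants: 8 4-bromo-1,2-bis(methoxymethoxy)benzene; 9 prenyl bromide
Product: 12 1-bromo-3,4-bis(methoxymethoxy)-2-(3-methylbut-2-en-1-yl)benzene, via ortho-bromoaryllithium 10 (not isolated), via arylcopper 11 (not isolated)
Conditions: LDA, THF, −78 °C; CuBr·SMe2, −78 °C; 9, −78 → 0 °C
Reagents that add atoms: lithium diisopropylamide, CC(C)N([Li])C(C)C (lithium of intermediate 10 only); copper(I) bromide–dimethyl sulfide, Br[Cu].CSC (copper of intermediate 11 only)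
Why: Directed ortho-metalation with the non-nucleophilic amide LDA (no bromine–lithium exchange) removes the most acidic proton, the one flanked by bromine and the chelating MOM ether, the ortho-bromoaryllithium is kept at −78 °C so that it does not lose LiBr, and after transmetalation the arylcopper should substitute prenyl bromide at its primary carbon (copper-mediated SN2 allylic substitution).

Step 6
Reactants: 12 1-bromo-3,4-bis(methoxymethoxy)-2-(3-methylbut-2-en-1-yl)benzene; 13 trimethylsilylacetylene
Product: 14 {[3,4-bis(methoxymethoxy)-2-(3-methylbut-2-en-1-yl)phenyl]ethynyl}trimethylsilane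
Conditions: Pd(PhCN)2Cl2 (3 mol %), [(t-Bu)3PH]BF4 (6 mol %), CuI (2 mol %), i-Pr2NH, dioxane, rt → 50 °C
Reagents that add atoms: none
Why: Sonogashira coupling; the Pd/P(t-Bu)3 catalyst adds oxidatively to electron-rich, ortho-substituted aryl bromides near room temperature, and the neighbouring trisubstituted prenyl alkene could only undergo a disfavoured 4-exo or 5-endo Heck closure, so alkynylation should win.

Step 7
Reactants: 14 {[3,4-bis(methoxymethoxy)-2-(3-methylbut-2-en-1-yl)phenyl]ethynyl}trimethylsilane
Product: 15 1-ethynyl-3,4-bis(methoxymethoxy)-2-(3-methylbut-2-en-1-yl)benzene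
Conditions: K2CO3 (cat.), MeOH, rt
Reagents that add atoms: none
Why: Base-catalysed methanolysis of the alkynyl C–Si bond (protodesilylation) is selective for the TMS–alkyne and leaves the MOM ethers and the alkene alone.

Step 8
Reactants: 6 2-iodo-5-(methoxymethoxy)-4-methylphenol; 15 1-ethynyl-3,4-bis(methoxymethoxy)-2-(3-methylbut-2-en-1-yl)benzene; 16 carbon monoxide
Product: 19 2-[3,4-bis(methoxymethoxy)-2-(3-methylbut-2-en-1-yl)phenyl]-7-(methoxymethoxy)-6-methyl-4H-chromen-4-one, via ortho-hydroxyaryl ynone 17 (not isolated), via diethylamino enaminone 18 (not isolated)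
Conditions: PdCl2(dppf) (5 mol %), Et2NH (solvent), CO (20 atm), 120 °C, no copper
Reagents that add atoms: diethylamine, CCNCC (nitrogen and ethyl groups of intermediate 18 only, released again on ring closure)
Why: Pd(0) adds oxidatively to the C–I bond of 6, CO inserts to give an aroyl–Pd(II) species, and the amine-deprotonated alkyne 15 is transferred to palladium and reductively eliminated, which forms C4a–C4 and C4–C3 in the ortho-hydroxyaryl ynone 17. Diethylamine then adds to the ynone β-carbon to give enaminone 18, and the phenol closes ring C through O1–C2 by a 6-endo conjugate addition–elimination that expels the amine. The closest known reaction type is the palladium-catalysed carbonylative Sonogashira coupling–cyclisation of ortho-iodophenols with terminal alkynes to flavones. No stereocentre is formed. The step needs the flavone rather than the aurone (5-exo attack on the ynone) or the non-carbonylative 2-arylbenzofuran: the secondary amine turns the ynone into an enaminone whose only electrophilic carbon is C2, and copper-free conditions under 20 atm CO let CO insertion into the electron-rich aryl–Pd bond outrun direct alkynylation. The basic, acid-free medium should leave the three MOM ethers and the prenyl alkene untouched.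

Step 9
Reactants: 19 2-[3,4-bis(methoxymethoxy)-2-(3-methylbut-2-en-1-yl)phenyl]-7-(methoxymethoxy)-6-methyl-4H-chromen-4-one
Product: 22 2-[3,4-bis(methoxymethoxy)-2-(3-methylbut-2-en-1-yl)phenyl]-3-hydroxy-7-(methoxymethoxy)-6-methyl-4H-chromen-4-one, via 3-lithioflavone 20 (not isolated), via flavone-3-boronate 21 (not isolated)
Conditions: 19 + B(Oi-Pr)3, THF, LDA added at −78 °C (in situ trap); then AcOH, 30 % aq H2O2, 0 °C
Reagents that add atoms: hydrogen peroxide, OO; triisopropyl borate, CC(C)OB(OC(C)C)OC(C)C (boron and isopropoxy groups of intermediate 21 only); lithium diisopropylamide, CC(C)N([Li])C(C)C (lithium of intermediate 20 only)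
Why: Kinetic, carbonyl-directed deprotonation of the vinylic C3–H of the chromone by LDA with immediate capture of the vinyl-lithium by the borate, then ipso oxidation of the C3–B bond by hydrogen peroxide (lithiation–borylation–oxidation), should install the 3-OH, and none of these reagents attacks the unactivated trisubstituted prenyl alkene.

Step 10
Reactants: 22 2-[3,4-bis(methoxymethoxy)-2-(3-methylbut-2-en-1-yl)phenyl]-3-hydroxy-7-(methoxymethoxy)-6-methyl-4H-chromen-4-one
Product: 23 2-[3,4-dihydroxy-2-(3-methylbut-2-en-1-yl)phenyl]-3,7-dihydroxy-6-methyl-4H-chromen-4-one (target)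
Conditions: 3 M aq HCl, MeOH/THF, 45 °C, argon
Reagents that add atoms: none
Why: Acid-catalysed trans-acetalisation of the three aryl MOM ethers to methanol proceeds under dilute acid at mild temperature, conditions under which the prenyl group ortho to the freed 3'-OH should not yet cyclise to a chromane.

## Compound list

1 | 5-bromo-2-methylphenol | Cc1ccc(Br)cc1O | starting material
2 | 4-bromo-2-(methoxymethoxy)-1-methylbenzene | Cc1ccc(Br)cc1OCOC | intermediate
3 | [3-(methoxymethoxy)-4-methylphenyl]lithium | Cc1ccc([Li])cc1OCOC | intermediate (not isolated)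
4 | dimethyl [3-(methoxymethoxy)-4-methylphenyl]boronate | Cc1ccc(B(OC)OC)cc1OCOC | intermediate (not isolated)
5 | 3-(methoxymethoxy)-4-methylphenol | Cc1ccc(O)cc1OCOC | intermediate
6 | 2-iodo-5-(methoxymethoxy)-4-methylphenol | Cc1cc(I)c(O)cc1OCOC | intermediate
7 | 4-bromocatechol (4-bromobenzene-1,2-diol) | Oc1ccc(Br)cc1O | starting material
8 | 4-bromo-1,2-bis(methoxymethoxy)benzene | COCOc1ccc(Br)cc1OCOC | intermediate
9 | prenyl bromide (1-bromo-3-methylbut-2-ene) | CC(C)=CCBr | starting material
10 | [6-bromo-2,3-bis(methoxymethoxy)phenyl]lithium | [Li]c1c(Br)ccc(OCOC)c1OCOC | intermediate (not isolated)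
11 | [6-bromo-2,3-bis(methoxymethoxy)phenyl]copper | [Cu]c1c(Br)ccc(OCOC)c1OCOC | intermediate (not isolated)
12 | 1-bromo-3,4-bis(methoxymethoxy)-2-(3-methylbut-2-en-1-yl)benzene | CC(C)=CCc1c(Br)ccc(OCOC)c1OCOC | intermediate
13 | trimethylsilylacetylene (ethynyltrimethylsilane) | C#C[Si](C)(C)C | starting material
14 | {[3,4-bis(methoxymethoxy)-2-(3-methylbut-2-en-1-yl)phenyl]ethynyl}trimethylsilane | CC(C)=CCc1c(C#C[Si](C)(C)C)ccc(OCOC)c1OCOC | intermediate
15 | 1-ethynyl-3,4-bis(methoxymethoxy)-2-(3-methylbut-2-en-1-yl)benzene | C#Cc1ccc(OCOC)c(OCOC)c1CC=C(C)C | intermediate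
16 | carbon monoxide | [C-]#[O+] | starting material
17 | 3-[3,4-bis(methoxymethoxy)-2-(3-methylbut-2-en-1-yl)phenyl]-1-[2-hydroxy-4-(methoxymethoxy)-5-methylphenyl]prop-2-yn-1-one | CC(C)=CCc1c(C#CC(=O)c2cc(C)c(OCOC)cc2O)ccc(OCOC)c1OCOC | intermediate (not isolated)
18 | (E)-3-[3,4-bis(methoxymethoxy)-2-(3-methylbut-2-en-1-yl)phenyl]-3-(diethylamino)-1-[2-hydroxy-4-(methoxymethoxy)-5-methylphenyl]prop-2-en-1-one (drawn E; either geometry can close) | CCN(CC)/C(=C/C(=O)c1cc(C)c(OCOC)cc1O)c1ccc(OCOC)c(OCOC)c1CC=C(C)C | intermediate (not isolated)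
19 | 2-[3,4-bis(methoxymethoxy)-2-(3-methylbut-2-en-1-yl)phenyl]-7-(methoxymethoxy)-6-methyl-4H-chromen-4-one | CC(C)=CCc1c(-c2cc(=O)c3cc(C)c(OCOC)cc3o2)ccc(OCOC)c1OCOC | intermediate
20 | {2-[3,4-bis(methoxymethoxy)-2-(3-methylbut-2-en-1-yl)phenyl]-7-(methoxymethoxy)-6-methyl-4-oxo-4H-chromen-3-yl}lithium | CC(C)=CCc1c(-c2oc3cc(OCOC)c(C)cc3c(=O)c2[Li])ccc(OCOC)c1OCOC | intermediate (not isolated)
21 | dipropan-2-yl {2-[3,4-bis(methoxymethoxy)-2-(3-methylbut-2-en-1-yl)phenyl]-7-(methoxymethoxy)-6-methyl-4-oxo-4H-chromen-3-yl}boronate | CC(C)=CCc1c(-c2oc3cc(OCOC)c(C)cc3c(=O)c2B(OC(C)C)OC(C)C)ccc(OCOC)c1OCOC | intermediate (not isolated)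
22 | 2-[3,4-bis(methoxymethoxy)-2-(3-methylbut-2-en-1-yl)phenyl]-3-hydroxy-7-(methoxymethoxy)-6-methyl-4H-chromen-4-one | CC(C)=CCc1c(-c2oc3cc(OCOC)c(C)cc3c(=O)c2O)ccc(OCOC)c1OCOC | intermediate
23 | 2-[3,4-dihydroxy-2-(3-methylbut-2-en-1-yl)phenyl]-3,7-dihydroxy-6-methyl-4H-chromen-4-one | CC(C)=CCc1c(-c2oc3cc(O)c(C)cc3c(=O)c2O)ccc(O)c1O | target

## Step count and risks

Total step count: 10 (ring A: steps 1–3; ring B: steps 4–7; union and finish: steps 8–10).
Longest linear sequence: 7 steps (4, 5, 6, 7, 8, 9, 10, from 4-bromocatechol).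

Steps most likely to fail:

1. Step 8. Oxidative addition into the electron-rich, phenoxide-bearing aryl iodide may be slow. The aroyl-palladium intermediate may be intercepted by diethylamine (amide formation) or bypassed by direct alkynylation followed by benzofuran closure. Transfer of the ortho-prenylated alkyne may also be sluggish. The fallback sets out from 5 and 15 and comes back at 19, building the same ynone without CO. Magnesium-mediated ortho-formylation of 5 (MgCl2, Et3N, paraformaldehyde, MeCN, reflux) should give 2-hydroxy-4-(methoxymethoxy)-5-methylbenzaldehyde F1. Alkyne 15 is deprotonated (n-BuLi, THF, −78 °C) to lithium [3,4-bis(methoxymethoxy)-2-(3-methylbut-2-en-1-yl)phenyl]acetylide F2, which adds to F1 (phenol first deprotonated with NaH) to give the racemic propargylic alcohol 3-[3,4-bis(methoxymethoxy)-2-(3-methylbut-2-en-1-yl)phenyl]-1-[2-hydroxy-4-(methoxymethoxy)-5-methylphenyl]prop-2-yn-1-ol F3. Oxidation with MnO2 in CH2Cl2 gives ynone 17, and Et2NH in EtOH at 60 °C should close it through enaminone 18 to flavone 19.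

2. Step 9. LDA may instead remove a proton from the 2'-CH2 of the prenyl group, which is benzylic, allylic and vinylogous to the carbonyl through ring B, or metalate next to a MOM ether. Capture by the borate may lag behind anion equilibration, and the flavonol may degrade under the oxidant. The fallback is an Algar–Flynn–Oyamada route that sets out from 6 and 12 and comes back at 22. Iodophenol 6 with n-BuLi (2.1 equiv, THF, −78 °C) gives lithium 2-lithio-5-(methoxymethoxy)-4-methylphenoxide F4, which is acylated by N-methoxy-N-methylacetamide to 1-[2-hydroxy-4-(methoxymethoxy)-5-methylphenyl]ethan-1-one F5. Bromide 12 undergoes bromine–lithium exchange (n-BuLi, THF, −78 °C) to [3,4-bis(methoxymethoxy)-2-(3-methylbut-2-en-1-yl)phenyl]lithium F6, which is formylated with DMF to 3,4-bis(methoxymethoxy)-2-(3-methylbut-2-en-1-yl)benzaldehyde F7. Claisen–Schmidt condensation of F5 with F7 (KOH, EtOH, rt) should give (E)-3-[3,4-bis(methoxymethoxy)-2-(3-methylbut-2-en-1-yl)phenyl]-1-[2-hydroxy-4-(methoxymethoxy)-5-methylphenyl]prop-2-en-1-one F8. Alkaline hydrogen peroxide (NaOH, 30 % H2O2, MeOH, 0 °C → rt), a nucleophilic oxidant that ignores the electron-rich prenyl alkene, should cyclise and oxidise F8 to 22, which goes on to step 10.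

3. Step 5. The ortho-bromoaryllithium may lose LiBr to an aryne if the temperature drifts. The crowded arylcopper may react slowly with prenyl bromide or attack its tertiary terminus (SN2′), giving the 1,1-dimethylallyl isomer. The fallback sets out from 8 and comes back at 12, building the prenyl group in two stages. Arylcopper 11, generated from 8 exactly as in step 5, is alkylated with allyl bromide, an unhindered electrophile with no regiochemical ambiguity, to give 1-bromo-3,4-bis(methoxymethoxy)-2-(prop-2-en-1-yl)benzene F9. Cross-metathesis of F9 with excess 2-methylbut-2-ene (second-generation ruthenium benzylidene catalyst with an N-heterocyclic carbene ligand, CH2Cl2, 40 °C) should convert the allyl group into the prenyl group of 12.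

## Further compounds

F1 | step 8 | 2-hydroxy-4-(methoxymethoxy)-5-methylbenzaldehyde | Cc1cc(C=O)c(O)cc1OCOC
F2 | step 8 | lithium [3,4-bis(methoxymethoxy)-2-(3-methylbut-2-en-1-yl)phenyl]acetylide | [Li]C#Cc1ccc(OCOC)c(OCOC)c1CC=C(C)C
F3 | step 8 | 3-[3,4-bis(methoxymethoxy)-2-(3-methylbut-2-en-1-yl)phenyl]-1-[2-hydroxy-4-(methoxymethoxy)-5-methylphenyl]prop-2-yn-1-ol (racemic) | CC(C)=CCc1c(C#CC(O)c2cc(C)c(OCOC)cc2O)ccc(OCOC)c1OCOC
F4 | step 9 | lithium 2-lithio-5-(methoxymethoxy)-4-methylphenoxide | [Li]Oc1cc(OCOC)c(C)cc1[Li]
F5 | step 9 | 1-[2-hydroxy-4-(methoxymethoxy)-5-methylphenyl]ethan-1-one | CC(=O)c1cc(C)c(OCOC)cc1O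
F6 | step 9 | [3,4-bis(methoxymethoxy)-2-(3-methylbut-2-en-1-yl)phenyl]lithium | [Li]c1ccc(OCOC)c(OCOC)c1CC=C(C)C
F7 | step 9 | 3,4-bis(methoxymethoxy)-2-(3-methylbut-2-en-1-yl)benzaldehyde | CC(C)=CCc1c(C=O)ccc(OCOC)c1OCOC
F8 | step 9 | (E)-3-[3,4-bis(methoxymethoxy)-2-(3-methylbut-2-en-1-yl)phenyl]-1-[2-hydroxy-4-(methoxymethoxy)-5-methylphenyl]prop-2-en-1-one | CC(C)=CCc1c(/C=C/C(=O)c2cc(C)c(OCOC)cc2O)ccc(OCOC)c1OCOC
F9 | step 5 | 1-bromo-3,4-bis(methoxymethoxy)-2-(prop-2-en-1-yl)benzene | C=CCc1c(Br)ccc(OCOC)c1OCOC
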